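At late times product in red can reach at most 90.0 % of the starting material, because second substrate is the limiting reagent, charged at less than starting material, and the enzyme's lifetime capacity, 0.564 M of product, is larger than that charge. The question here is what 30 s allows.

| setting | red | ochre | amber | teal |
|---|---|---|---|---|
| starting material | 0.20 M | 0.20 M | 0.20 M | 0.20 M (fed, over 20 s) |
| second substrate | 0.180 M | 0.180 M (in portions, 4, over 20 s) | 0.180 M (fed, over 20 s) | 0.180 M |
| enzyme | 20 µM | 20 µM | 20 µM | 20 µM |
| time | 30 s | 30 s | 30 s | 30 s |
| remark | everything together at the start | first portion at the start, last at 20 s | all else is in the flask from the start; the feed brings no volume worth counting | all else is in the flask from the start; the feed brings no volume worth counting |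

    second substrate + starting complex ⇌ ternary complex (K1 = 15 L mol⁻¹, k1 = 1.83 × 10⁵ L mol⁻¹ s⁻¹)
    ternary complex → enzyme + product (k2 = 406 s⁻¹)
    ternary complex → spent catalyst (k3 = 0.0144 s⁻¹)
    starting material + enzyme ⇌ starting complex (K4 = 15.8 L mol⁻¹, k4 = 1.37 × 10⁵ L mol⁻¹ s⁻¹)

- which flask leads in amount of product, in percent of the starting material charged ("all alike" within 1.5 percentage points) (red / ochre / amber / teal / all alike)
- how much product is there at the end, in percent of the starting material charged: red
- how much product is there at the end, in percent of the starting material charged: ochre
- how much product is there at the end, in percent of the starting material charged: amber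
- how much product is there at the end, in percent of the starting material charged: teal

1. Product forms from ternary complex. So yield equals a ceiling times the mean share of catalyst held as ternary complex. The ceiling is 122 %, the yield if every enzyme stayed ternary complex for the whole time. It is the same for the four flasks, which share enzyme, time and charge.

2. At the charge of starting material, free enzyme binds it with a time constant of 3.65 × 10⁻⁵ s, and ternary complex turns over in 0.00246 s. Both are far shorter than 30 s, so the complexes follow the substrates. At steady state, ternary over starting complex is g times second substrate, with g = 14.5 L mol⁻¹.

3. Extreme one: red's substrates stay at their charge and no catalyst dies. The share is 65.8 %, so the yield is 80.2 %.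

4. Extreme two: red's substrates stand from the start where that yield leaves them. The share is 9.79 %, so the yield is 11.9 %. Red lies between the extremes.

5. Replace the falling curve by its mean. Try 0.7 of extreme one, 56.1 %. Take the share at the midpoint of that yield and remove the mean catalyst lost. This returns 60.2 %. I take the middle of the two and commit to 58.2 % for red.

6. Ochre's first portion gives a share of 33.0 %, less than red's. Amber and teal begin with one substrate absent. I pick red.

7. The forecast also picks red, with 56.2 % for red, less than my figure, then 46.7 % for ochre, 46.5 % for amber and 50.9 % for teal. Its ground: dosing keeps a substrate low, so that “every dosed flask loses rate”.

8. The simulation puts red first at 56.2 %, with ochre 46.7 %, amber 46.4 % and teal 51.0 %.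

9. Divided by the ceiling, red's reading is a mean share of 46.1 %. Now take the neighbour flask: red with 0.045 M of second substrate. Its ceiling is unchanged, and its start share equals ochre's first-portion share, so extreme one gives 40.3 %. But its second substrate allows 22.5 % of the starting material, less. The neighbour flask reaches 19.6 %, a mean share of 16.1 %, and its ternary complex ends at 5.28 % of the catalyst.

The constants used here were set for the occasion; the run is a simulation.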